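**Retrosynthetic overview**

1. Atom numbers follow the Stemona alkaloids: pyrrole N4, C1–C3, C9a; azepane C5–C9; carbocycle C9–C12 (ethyl on C10, O on C11); ring lactone C13 (methyl), C14; side-chain lactone C18–C21. In this numbering the target is 9R,10R,11S,12R,13R,18R,20S. Last disconnection: the side-chain lactone, by Friedel–Crafts acylation of pyrrole C3 with (S)-methylsuccinic anhydride (brings C20) and catalyst-controlled reduction of the C18 ketone.
2. Carbocycle and ring lactone: the C1–C12 bond, by intramolecular Friedel–Crafts Michael addition of pyrrole C1 to an α-methylbutenolide tethered through C11 (butenolide from ring-closing metathesis). The tether forces the cis fusion at C12; convex-face protonation sets C13.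
3. Azepine (key step): N4–C5 and C8–C9 are made in one flask by a (4+3) annulation of a 1-azafulvene with 4-chlorobutylmagnesium bromide. The enabling feature is the N4–C9a–C9 unit where the azepane ring meets the pyrrole: the pyrrole nitrogen and the exocyclic α-carbon C9 are the two ends of a latent 2-methide-2H-pyrrole (C9 electrophilic, N4 nucleophilic once the pyrrole is re-aromatised). The azafulvene is released from N-Boc-pyrrole and an aldehyde (C9a–C9 bond) by an N→O Boc shift, so Boc is a relay leaving group that the step itself removes.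
4. C10 and C11 come from an Evans syn-aldol reaction (butanoyl imide + acrolein); C9 is set in the key step by allylic strain from C10.
5. Order of ring formation: pyrrole (purchased) → azepine → butenolide → six-membered carbocycle (the butenolide becomes the fused lactone) → side-chain lactone.

Key step: step 6

**Route**

Step 1
Reactants: 1 (S)-4-benzyloxazolidin-2-one; 2 butanoyl chloride
Product: 3 (S)-4-benzyl-3-butanoyloxazolidin-2-one
Conditions: n-BuLi, THF, −78 °C; then 2, −78 → 0 °C
Reagents that add atoms: none
Why: N-acylation of the lithiated Evans oxazolidinone by the acid chloride; no stereocentre is formed and the auxiliary centre is not touched.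

Step 2
Reactants: 3; 4 acrolein
Product: 5 (S)-4-benzyl-3-[(2S,3R)-2-ethyl-3-hydroxypent-4-enoyl]oxazolidin-2-one
Conditions: Bu2BOTf, i-Pr2NEt, CH2Cl2, 0 °C; 4, −78 → 0 °C; then pH 7 buffer, MeOH, H2O2
Reagents that add atoms: none
Why: Evans boron aldol reaction; the Z-boron enolate reacts through a closed Zimmerman–Traxler transition state in which the benzyl group of the auxiliary shields one enolate face, which should give the syn (2S,3R) adduct and so set C10 and C11.

Step 3
Reactants: 5
Product: 6 (2S,3R)-2-ethyl-3-hydroxy-N-methoxy-N-methylpent-4-enamide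
Conditions: MeNH(OMe)·HCl, AlMe3, CH2Cl2, −20 → 0 °C
Reagents that add atoms: N,O-dimethylhydroxylamine hydrochloride, CNOC.Cl
Why: aluminium amide transamidation of the imide to the Weinreb amide, assisted by the free β-hydroxyl group; the α-centre is not enolised and the auxiliary is recovered.

Step 4
Reactants: 6
Product: 7 (2S,3R)-3-[(tert-butyldimethylsilyl)oxy]-2-ethyl-N-methoxy-N-methylpent-4-enamide
Conditions: TBSOTf, 2,6-lutidine, CH2Cl2, 0 °C
Reagents that add atoms: tert-butyldimethylsilyl trifluoromethanesulfonate, CC(C)(C)[Si](C)(C)OS(=O)(=O)C(F)(F)F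
Why: silylation of the secondary alcohol; the bulky silyl ether later makes the C11 group the large substituent that directs the key step and is a poor leaving group next to the azafulvene.

Step 5
Reactants: 7
Product: 8 (2S,3R)-3-[(tert-butyldimethylsilyl)oxy]-2-ethylpent-4-enal
Conditions: i-Bu2AlH, THF, −78 °C; aq. Rochelle salt; used at once
Reagents that add atoms: none
Why: hydride reduction of the Weinreb amide stops at the chelated tetrahedral intermediate and gives the aldehyde on work-up; at −78 °C the α-centre should not epimerise.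

Step 6
Reactants: 8; 9 tert-butyl 1H-pyrrole-1-carboxylate; 10 1-bromo-4-chlorobutane
Product: 17 (9R)-9-[(3R,4R)-4-[(tert-butyldimethylsilyl)oxy]hex-5-en-3-yl]-6,7,8,9-tetrahydro-5H-pyrrolo[1,2-a]azepine, via Grignard reagent 11 (not isolated), via lithiopyrrole 12 (not isolated), via N-Boc alkoxide 13 (not isolated), via carbonate 14 (not isolated), via azafulvene 15 (not isolated), via chloride 16 (not isolated)
Conditions: 9, lithium 2,2,6,6-tetramethylpiperidide (LiTMP), THF, −78 °C; 8, −78 °C; 11 (from 10, Mg, THF; 3 equiv), −78 → 0 °C; then t-BuOK, 18-crown-6, 50 °C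
Reagents that add atoms: none
Why: Proposed new method: a Boc-relay azafulvene (4+3) annulation in which lithiopyrrole 12 adds to aldehyde 8, the lithium alkoxide 13 takes over the Boc group by a 1,4 N→O shift through a five-membered transition state, and the freed pyrrolide 14 expels tert-butyl carbonate (E1cB) to give the 1-azafulvene 15. Grignard reagent 11 then adds to the exocyclic C9 (1,6-addition that re-aromatises the pyrrole, C8–C9 bond), and the pyrrolide 16, as its potassium salt, closes the azepine by intramolecular N-alkylation at C5 (7-exo-tet SN2, N4–C5 bond). The closest known reaction types are the base-induced N→O Boc migration of N-Boc-2-(hydroxyalkyl)pyrroles and -indoles, the addition of Grignard reagents to azafulvenes released from 2-(1-sulfonylalkyl)pyrroles, and the N-alkylation of potassium pyrrolides with t-BuOK/18-crown-6; new is their union in one flask on an α-branched aldehyde. The new stereocentre C9 is controlled by C10: allylic 1,3-strain holds the C10–H bond in the plane of the C9=C9a double bond, so ethyl and the bulky C11(OTBS)(vinyl) group lie on opposite faces and the Grignard reagent should attack anti to the latter, which gives 9R (C8 and ethyl trans in the later carbocycle); the C9 configuration of 13 and 14 is irrelevant because both epimers converge on 15. The step needs addition to win over deprotonation of the azafulvene at C10 and over its dimerisation (secured by the excess of Grignard reagent already present while 15 is released slowly on warming), and N- over C-alkylation (secured by the potassium counter-ion with crown ether, and by the four-carbon chain, which can reach only N4 or C1).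

Step 7
Reactants: 17
Product: 18 (3R,4R)-4-[(9R)-6,7,8,9-tetrahydro-5H-pyrrolo[1,2-a]azepin-9-yl]hex-1-en-3-ol
Conditions: Bu4NF, THF, 0 °C → rt
Reagents that add atoms: none
Why: fluoride cleavage of the silyl ether; no stereocentre is touched.

Step 8
Reactants: 18; 19 methacryloyl chloride
Product: 20 (3R,4R)-4-[(9R)-6,7,8,9-tetrahydro-5H-pyrrolo[1,2-a]azepin-9-yl]hex-1-en-3-yl 2-methylprop-2-enoate
Conditions: Et3N, DMAP (cat.), CH2Cl2, 0 °C
Reagents that add atoms: none
Why: DMAP-catalysed O-acylation of the allylic alcohol, which is faster than C-acylation of the pyrrole at 0 °C; C11 keeps its configuration.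

Step 9
Reactants: 20
Product: 21 (5S)-3-methyl-5-{(1R)-1-[(9R)-6,7,8,9-tetrahydro-5H-pyrrolo[1,2-a]azepin-9-yl]propyl}furan-2(5H)-one
Conditions: second-generation Grubbs catalyst (5 mol%), toluene (5 mM), 80 °C
Reagents that add atoms: none
Why: ring-closing olefin metathesis between the vinyl group and the methacrylate alkene closes the α-methylbutenolide with loss of ethene; no stereocentre is touched (the descriptor at C11 changes only by priority).

Step 10
Reactants: 21
Product: 22 (9R,10R,11S,12R,13R)-tetracyclic lactone (the target without its C3 side chain: pyrrole fused to the azepane and to the C9–C12 carbocycle, which carries the cis-fused 13-methyl-γ-lactone; C3–H)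
Conditions: Me2AlCl (1.5 equiv), CH2Cl2 (5 mM), −78 → 0 °C; then sat. aq. NH4Cl, −78 °C
Reagents that add atoms: none
Why: intramolecular Friedel–Crafts Michael addition (6-exo-trig) of pyrrole C1, the only ring carbon the three-atom tether lets reach C12, to the aluminium-activated butenolide, as in the classical β-cyclisation of 4-(pyrrol-2-yl)butanoic acids; because C11 carries the tether, C1 must add to the butenolide face syn to C10 (cis fusion, 12R), and the aluminium enolate should be protonated on work-up from the convex face anti to the new C1–C12 bond (13R, methyl cis to C1).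

Step 11
Reactants: 23 (S)-2-methylbutanedioic acid
Product: 24 (S)-3-methyloxolane-2,5-dione
Conditions: AcCl, reflux
Reagents that add atoms: none
Why: cyclodehydration of the 1,4-diacid to the five-membered anhydride; the α-centre is not enolised under these acidic conditions.

Step 12
Reactants: 22; 24
Product: 25 (2S)-2-methyl-4-oxo-4-[C3 of tetracycle 22]butanoic acid
Conditions: AlCl3, CH2Cl2, −20 → 0 °C
Reagents that add atoms: none
Why: Friedel–Crafts acylation at the only free pyrrole α-carbon C3; the anhydride should open mainly at its less hindered carbonyl (next to CH2), which leaves the C20 methyl α to the free carboxyl group, with C20 unchanged from 23.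

Step 13
Reactants: 25
Product: 26 methyl (2S)-2-methyl-4-oxo-4-[C3 of tetracycle 22]butanoate
Conditions: MeI, KHCO3, DMF, rt
Reagents that add atoms: iodomethane, CI
Why: SN2 O-methylation of the carboxylate protects the acid for the borane reduction; the weak base does not enolise C13 or C20.

Step 14
Reactants: 26
Product: 28 target CNP0232452.4 (9R,10R,11S,12R,13R,18R,20S), via hydroxy ester 27 (not isolated)
Conditions: (S)-2-methyl-CBS-oxazaborolidine, BH3·SMe2, THF, −20 → 0 °C; MeOH; then DBU (cat.), toluene, rt
Reagents that add atoms: none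
Why: Corey–Bakshi–Shibata reduction, in which the (S)-oxazaborolidine should deliver hydride to the face that gives the R carbinol when the heteroaryl group is the large and CH2 the small substituent (18R); the γ-hydroxy ester then lactonises under base catalysis to the trans side-chain lactone, without acid that would ionise the pyrrol-2-yl carbinyl C–O bond.

**Compound list**

1 | (S)-4-benzyloxazolidin-2-one | O=C1N[C@@H](Cc2ccccc2)CO1 | starting material
2 | butanoyl chloride | CCCC(Cl)=O | starting material
3 | (S)-4-benzyl-3-butanoyloxazolidin-2-one | CCCC(=O)N1[C@@H](Cc2ccccc2)COC1=O | intermediate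
4 | acrolein (prop-2-enal) | C=CC=O | starting material
5 | (S)-4-benzyl-3-[(2S,3R)-2-ethyl-3-hydroxypent-4-enoyl]oxazolidin-2-one | CC[C@H](C(=O)N1[C@@H](Cc2ccccc2)COC1=O)[C@H](O)C=C | intermediate
6 | (2S,3R)-2-ethyl-3-hydroxy-N-methoxy-N-methylpent-4-enamide | CC[C@H](C(=O)N(C)OC)[C@H](O)C=C | intermediate
7 | (2S,3R)-3-[(tert-butyldimethylsilyl)oxy]-2-ethyl-N-methoxy-N-methylpent-4-enamide | CC[C@H](C(=O)N(C)OC)[C@H](O[Si](C)(C)C(C)(C)C)C=C | intermediate
8 | (2S,3R)-3-[(tert-butyldimethylsilyl)oxy]-2-ethylpent-4-enal | CC[C@H](C=O)[C@H](O[Si](C)(C)C(C)(C)C)C=C | intermediate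
9 | tert-butyl 1H-pyrrole-1-carboxylate (N-Boc-pyrrole) | CC(C)(C)OC(=O)n1cccc1 | starting material
10 | 1-bromo-4-chlorobutane | ClCCCCBr | starting material
11 | 4-chlorobutylmagnesium bromide | ClCCCC[Mg]Br | intermediate
12 | tert-butyl 2-lithio-1H-pyrrole-1-carboxylate | [Li]c1cccn1C(=O)OC(C)(C)C | intermediate
13 | tert-butyl 2-[(1RS,2R,3R)-3-[(tert-butyldimethylsilyl)oxy]-2-ethyl-1-hydroxypent-4-en-1-yl]-1H-pyrrole-1-carboxylate (present as its lithium alkoxide; both C9 epimers) | CC[C@H](C(O)c1cccn1C(=O)OC(C)(C)C)[C@H](O[Si](C)(C)C(C)(C)C)C=C | intermediate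
14 | tert-butyl (1RS,2R,3R)-3-[(tert-butyldimethylsilyl)oxy]-2-ethyl-1-(1H-pyrrol-2-yl)pent-4-en-1-yl carbonate (present as its N-lithio salt) | CC[C@H](C(OC(=O)OC(C)(C)C)c1ccc[nH]1)[C@H](O[Si](C)(C)C(C)(C)C)C=C | intermediate
15 | 2-[(2R,3R)-3-[(tert-butyldimethylsilyl)oxy]-2-ethylpent-4-en-1-ylidene]-2H-pyrrole (1-azafulvene) | CC[C@H](C=C1C=CC=N1)[C@H](O[Si](C)(C)C(C)(C)C)C=C | intermediate
16 | 2-[(3R,4R,5R)-3-[(tert-butyldimethylsilyl)oxy]-9-chloro-4-ethylnon-1-en-5-yl]-1H-pyrrole (present as its N-metal salt) | CC[C@H]([C@@H](CCCCCl)c1ccc[nH]1)[C@H](O[Si](C)(C)C(C)(C)C)C=C | intermediate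
17 | (9R)-9-[(3R,4R)-4-[(tert-butyldimethylsilyl)oxy]hex-5-en-3-yl]-6,7,8,9-tetrahydro-5H-pyrrolo[1,2-a]azepine | CC[C@H]([C@H]1CCCCn2cccc12)[C@H](O[Si](C)(C)C(C)(C)C)C=C | intermediate
18 | (3R,4R)-4-[(9R)-6,7,8,9-tetrahydro-5H-pyrrolo[1,2-a]azepin-9-yl]hex-1-en-3-ol | CC[C@H]([C@H]1CCCCn2cccc12)[C@H](O)C=C | intermediate
19 | methacryloyl chloride (2-methylprop-2-enoyl chloride) | CC(=C)C(Cl)=O | starting material
20 | (3R,4R)-4-[(9R)-6,7,8,9-tetrahydro-5H-pyrrolo[1,2-a]azepin-9-yl]hex-1-en-3-yl 2-methylprop-2-enoate | CC[C@H]([C@H]1CCCCn2cccc12)[C@H](OC(=O)C(C)=C)C=C | intermediate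
21 | (5S)-3-methyl-5-{(1R)-1-[(9R)-6,7,8,9-tetrahydro-5H-pyrrolo[1,2-a]azepin-9-yl]propyl}furan-2(5H)-one | CC[C@H]([C@H]1CCCCn2cccc12)[C@@H]1OC(=O)C(C)=C1 | intermediate
22 | (9R,10R,11S,12R,13R)-tetracyclic lactone: pyrrole (N4, C1–C3, C9a) fused to the azepane (N4, C5–C9, C9a) and to the carbocycle (C1, C9a, C9, C10 with ethyl, C11, C12) carrying the cis-fused γ-lactone (O on C11, C13 methyl); C3–H | CC[C@H]1[C@@H]2OC(=O)[C@H](C)[C@@H]2c2ccn3c2[C@@H]1CCCC3 | intermediate
23 | (S)-2-methylbutanedioic acid ((S)-methylsuccinic acid) | OC(=O)C[C@H](C)C(=O)O | starting material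
24 | (S)-3-methyloxolane-2,5-dione ((S)-methylsuccinic anhydride) | O=C1C[C@H](C)C(=O)O1 | intermediate
25 | (2S)-2-methyl-4-oxo-4-[C3 of tetracycle 22]butanoic acid (9R,10R,11S,12R,13R,20S) | CC[C@H]1[C@@H]2OC(=O)[C@H](C)[C@@H]2c2cc(C(=O)C[C@H](C)C(=O)O)n3c2[C@@H]1CCCC3 | intermediate
26 | methyl (2S)-2-methyl-4-oxo-4-[C3 of tetracycle 22]butanoate | CC[C@H]1[C@@H]2OC(=O)[C@H](C)[C@@H]2c2cc(C(=O)C[C@H](C)C(=O)OC)n3c2[C@@H]1CCCC3 | intermediate
27 | methyl (2S,4R)-4-hydroxy-2-methyl-4-[C3 of tetracycle 22]butanoate (18R,20S) | CC[C@H]1[C@@H]2OC(=O)[C@H](C)[C@@H]2c2cc([C@H](O)C[C@H](C)C(=O)OC)n3c2[C@@H]1CCCC3 | intermediate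
28 | CNP0232452.4 (9R,10R,11S,12R,13R,18R,20S) | CC[C@H]1[C@@H]2OC(=O)[C@H](C)[C@@H]2c2cc([C@H]3C[C@H](C)C(=O)O3)n3c2[C@@H]1CCCC3 | target

**Step count and risks**

Total step count: 14. Longest linear sequence: 13 steps (steps 1–10 and 12–14; step 11 is a one-step branch).

Steps most likely to fail:

Step 6 (proposed new method). The Boc shift may stop at the cyclic carbamate. The azafulvene may be deprotonated at C10 to the 2-vinylpyrrolide, or may dimerise, before the Grignard reagent captures it. Ring closure may go through carbon C1 instead of nitrogen, and the facial selectivity at C9 may be poor. The fallback uses known chemistry, sets out from 8 and comes back at 17. Pyrrolylmagnesium bromide (pyrrole, EtMgBr, THF, −40 °C) is added to 8 to give the N–H carbinol F1. p-Toluenesulfinic acid (CH2Cl2, rt) converts it into the storable 2-(1-tosylalkyl)pyrrole F2. F2 with 3 equiv of 11 (THF, −78 → 0 °C) loses sulfinate and takes up the Grignard reagent at C9, and the chloride 16 is isolated this time. KOH in DMSO (rt) then closes the azepine by N-alkylation to 17.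

Step 10. Intermolecular attack through the free and more nucleophilic α-carbon C3 may give oligomers, the electron-rich pyrrole may decompose under the Lewis acid, and kinetic control at C13 may be lost. The fallback sets out from 21 and comes back at 25. C3 is acylated first with 24 and AlCl3 (CH2Cl2, −20 °C) to give the 3-acylated butenolide keto acid F3. The acyl group blocks C3, stabilises the ring against acid and makes C1 (position 4 of a 2-acylpyrrole) the preferred site of electrophilic attack. TfOH (CH2Cl2, 0 °C → rt) then closes the six-membered ring onto the butenolide to give 25.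

Step 14. Hydride transfer to the electron-rich 2-acylpyrrole carbonyl may be slow and poorly face-selective, and the C18–O bond may ionise. The fallback sets out from 26 and comes back at 28. NaBH4 with CeCl3·7H2O (MeOH, −40 °C), without facial control, should give 27 together with the (18S) hydroxy ester F4. DBU closes both lactones, and 28 is separated from the 18-epi lactone F5. F5 is recycled by acid-catalysed equilibration at C18 (camphorsulfonic acid cat., CH2Cl2; reversible heterolysis of the pyrrol-2-yl carbinyl C–O bond) and renewed separation.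

**Further compounds**

F1 | step 6 | (1RS,2R,3R)-3-[(tert-butyldimethylsilyl)oxy]-2-ethyl-1-(1H-pyrrol-2-yl)pent-4-en-1-ol | CC[C@H](C(O)c1ccc[nH]1)[C@H](O[Si](C)(C)C(C)(C)C)C=C
F2 | step 6 | 2-[(1RS,2S,3R)-3-[(tert-butyldimethylsilyl)oxy]-2-ethyl-1-(4-methylbenzenesulfonyl)pent-4-en-1-yl]-1H-pyrrole | CC[C@H](C(c1ccc[nH]1)S(=O)(=O)c1ccc(C)cc1)[C@H](O[Si](C)(C)C(C)(C)C)C=C
F3 | step 10 | (2S)-2-methyl-4-[(9R)-9-{(1R)-1-[(2S)-4-methyl-5-oxo-2,5-dihydrofuran-2-yl]propyl}-6,7,8,9-tetrahydro-5H-pyrrolo[1,2-a]azepin-3-yl]-4-oxobutanoic acid | CC[C@H]([C@H]1CCCCn2c(C(=O)C[C@H](C)C(=O)O)ccc12)[C@@H]1OC(=O)C(C)=C1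
F4 | step 14 | methyl (2S,4S)-4-hydroxy-2-methyl-4-[C3 of tetracycle 22]butanoate (18S,20S) | CC[C@H]1[C@@H]2OC(=O)[C@H](C)[C@@H]2c2cc([C@@H](O)C[C@H](C)C(=O)OC)n3c2[C@@H]1CCCC3
F5 | step 14 | 18-epi-28 (9R,10R,11S,12R,13R,18S,20S) | CC[C@H]1[C@@H]2OC(=O)[C@H](C)[C@@H]2c2cc([C@@H]3C[C@H](C)C(=O)O3)n3c2[C@@H]1CCCC3
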